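**Plan**
- Feature: in ring C the C4 ketone, bonded to C4a of ring A, sits directly beside the secondary alcohol at C3. This acyloin pair traces back to two formyl groups, one on ring A (C4) and one at the end of the O1–C2 side chain (C3).
- Cuts, in retrosynthetic order: the two O–MOM bonds (O5, O3'), then C3–C4 (benzoin), then O1–C2 (ether synthesis), then O5–MOM, O7–Me and C8–prenyl on ring A and C2–Br on the ring B arylacetate.
- Forward: rings A and B are bought as arenes and dressed separately, then joined through O1–C2. Ester and formyl group are reduced together and re-oxidised to the dialdehyde, and ring C closes last.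
- Stereochemistry: all material is racemic at C2 up to the dialdehyde. The chiral triazolylidene fixes C3 and, because C2 epimerises under the amine base, picks out (2R) by dynamic kinetic resolution. Trans is also the more stable relationship.
- Acidic methanolysis then frees the O5 and O3' phenols without touching C2 or C3.

Key step: step 10

Assumption: the absolute sense of induction of the aminoindanol triazolium salt on this dialdehyde cannot be read from precedent, so the salt, equally available as either enantiomer, is defined as the one that proves to give the (2R,3R) ketol.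

**Step 1**
Reactants: 1 2,4,6-trihydroxybenzaldehyde; 2 prenyl bromide (1-bromo-3-methylbut-2-ene)
Product: 3 2,4,6-trihydroxy-3-(3-methylbut-2-en-1-yl)benzaldehyde
Conditions: DBU (1.0 equiv), 2 (0.9 equiv), THF, 0 °C to rt
Reagents that add atoms: none
Why: Nuclear C-prenylation of an acylphloroglucinol: the delocalised phenoxide made by DBU takes up the soft allylic bromide at a ring carbon, the two open positions are equivalent by symmetry, and keeping 2 as the limiting partner holds back a second alkylation.

**Step 2**
Reactants: 3 2,4,6-trihydroxy-3-(3-methylbut-2-en-1-yl)benzaldehyde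
Product: 4 2,6-dihydroxy-4-methoxy-3-(3-methylbut-2-en-1-yl)benzaldehyde
Conditions: Me2SO4 (1.0 equiv), K2CO3 (1.0 equiv), acetone, rt
Reagents that add atoms: dimethyl sulfate, COS(=O)(=O)OC
Why: Williamson etherification under stoichiometric control: the hydroxyl para to the formyl group is the most acidic one and the only one that cannot chelate the carbonyl oxygen, and the hard electrophile Me2SO4 reacts at oxygen and not at the free ring carbon.

**Step 3**
Reactants: 4 2,6-dihydroxy-4-methoxy-3-(3-methylbut-2-en-1-yl)benzaldehyde
Product: 5 2-hydroxy-4-methoxy-6-(methoxymethoxy)-3-(3-methylbut-2-en-1-yl)benzaldehyde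
Conditions: MOMCl (1.05 equiv), i-Pr2NEt, CH2Cl2, 0 °C
Reagents that add atoms: chloromethyl methyl ether, COCCl
Why: Regioselective MOM ether formation: O6 is flanked by a ring hydrogen and reacts first, whereas O2 is squeezed between the prenyl and formyl groups and keeps its hydrogen bond to the aldehyde, which also stops a second protection.

**Step 4**
Reactants: 6 2-(3-hydroxy-4-methoxyphenyl)acetic acid
Product: 7 methyl 2-(3-hydroxy-4-methoxyphenyl)acetate
Conditions: MeOH, H2SO4 (cat.), reflux
Reagents that add atoms: methanol, CO
Why: Fischer esterification, which leaves the phenol untouched.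

**Step 5**
Reactants: 7 methyl 2-(3-hydroxy-4-methoxyphenyl)acetate
Product: 8 methyl 2-[4-methoxy-3-(methoxymethoxy)phenyl]acetate
Conditions: MOMCl, i-Pr2NEt, CH2Cl2, 0 °C to rt
Reagents that add atoms: chloromethyl methyl ether, COCCl
Why: Standard MOM ether formation on the only acidic hydroxyl, chosen so that both phenol protecting groups fall in one final operation.

**Step 6**
Reactants: 8 methyl 2-[4-methoxy-3-(methoxymethoxy)phenyl]acetate
Product: 10 methyl (±)-2-bromo-2-[4-methoxy-3-(methoxymethoxy)phenyl]acetate, via lithium enolate 9 (not isolated)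
Conditions: LiN(SiMe3)2, THF, −78 °C; cannulated into NBS, THF, −78 °C
Reagents that add atoms: N-bromosuccinimide, O=C1CCC(=O)N1Br; lithium hexamethyldisilazide, [Li+].C[Si](C)(C)[N-][Si](C)(C)C (supplies the lithium of 9)
Why: Electrophilic alpha-bromination of an ester enolate: the benzylic ester is deprotonated cleanly at −78 °C, inverse addition to NBS keeps the enolate from displacing bromide from product already formed, the ionic pathway avoids the ring and acetal bromination that radical conditions would invite, and the new centre (future C2) is racemic on purpose.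

**Step 7**
Reactants: 5 2-hydroxy-4-methoxy-6-(methoxymethoxy)-3-(3-methylbut-2-en-1-yl)benzaldehyde; 10 methyl (±)-2-bromo-2-[4-methoxy-3-(methoxymethoxy)phenyl]acetate
Product: 11 methyl (±)-2-[2-formyl-5-methoxy-3-(methoxymethoxy)-6-(3-methylbut-2-en-1-yl)phenoxy]-2-[4-methoxy-3-(methoxymethoxy)phenyl]acetate
Conditions: K2CO3, DMF, rt to 40 °C
Reagents that add atoms: none
Why: Williamson-type SN2 etherification forming O1–C2: the bromide is activated twice (benzylic and alpha to the ester), so even the hindered, chelated phenoxide of 5 should displace it at a mild temperature, below the point at which the product would close by aldol addition onto the formyl group.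

**Step 8**
Reactants: 11 methyl (±)-2-[2-formyl-5-methoxy-3-(methoxymethoxy)-6-(3-methylbut-2-en-1-yl)phenoxy]-2-[4-methoxy-3-(methoxymethoxy)phenyl]acetate
Product: 12 (±)-2-[2-(hydroxymethyl)-5-methoxy-3-(methoxymethoxy)-6-(3-methylbut-2-en-1-yl)phenoxy]-2-[4-methoxy-3-(methoxymethoxy)phenyl]ethan-1-ol
Conditions: LiAlH4, THF, 0 °C; Fieser work-up
Reagents that add atoms: none
Why: Exhaustive hydride reduction: no hydride reagent would stop an ester at the aldehyde beside a free aryl aldehyde, so both carbonyl groups are taken down to primary alcohols, with ethers, acetals and the alkene inert and a basic work-up to spare the acid-labile trialkoxybenzyl alcohol.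

**Step 9**
Reactants: 12 (±)-2-[2-(hydroxymethyl)-5-methoxy-3-(methoxymethoxy)-6-(3-methylbut-2-en-1-yl)phenoxy]-2-[4-methoxy-3-(methoxymethoxy)phenyl]ethan-1-ol
Product: 13 4-methoxy-6-(methoxymethoxy)-2-{1-[4-methoxy-3-(methoxymethoxy)phenyl]-2-oxoethoxy}-3-(3-methylbut-2-en-1-yl)benzaldehyde (dialdehyde; racemic and labile at C2)
Conditions: Dess–Martin periodinane (2.4 equiv), pyridine, CH2Cl2, 0 °C to rt; filtered and used at once
Reagents that add atoms: none
Why: Double Dess–Martin oxidation: both primary alcohols go to aldehydes under near-neutral, water-free conditions without over-oxidation, pyridine takes up the acetic acid, and racemisation at C2 is of no concern since the racemate is wanted.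

**Step 10**
Reactants: 13 dialdehyde (racemic, C2 epimerising)
Product: 14 (2R,3R)-3-hydroxy-7-methoxy-5-(methoxymethoxy)-2-[4-methoxy-3-(methoxymethoxy)phenyl]-8-(3-methylbut-2-en-1-yl)chroman-4-one
Conditions: cis-5a,10b-dihydro-2-(pentafluorophenyl)-4H,6H-indeno[2,1-b]-1,2,4-triazolo[4,3-d]-1,4-oxazinium tetrafluoroborate (20 mol%; the enantiomer that furnishes the (2R,3R) ketol), i-Pr2NEt (50 mol%), 4 Å MS, degassed toluene (0.02 M), Ar, 30 °C
Reagents that add atoms: none
Why: Proposed new method: the triazolylidene freed by the amine binds the formyl carbon on ring A, a 1,2-proton shift turns this adduct into a nucleophilic enaminol whose carbon (the future C4) bonds to the carbonyl carbon of the side-chain aldehyde (C3), and loss of the azolium from the resulting alkoxide unveils the C4 ketone. The closest known reaction types are the triazolium-catalysed intramolecular aldehyde–ketone crossed benzoin leading to 3-hydroxychroman-4-ones, its dynamic kinetic resolution variant with base-labile alpha-stereocentres, and the azolium-catalysed cyclisation of aliphatic dialdehydes to cyclic ketols, whereas an aryl aldehyde paired with an enolisable aldehyde and resolved at its alpha-carbon has not been shown. Ring C closes in the 6-exo-trig mode. C3 is set by the catalyst, whose indane wall leaves one face of the enaminol open and thereby fixes which face of the C3 carbonyl is attacked, while C2 is set by dynamic kinetic resolution, because the C2–H (alpha to CHO, benzylic, alpha to aryloxy) should exchange under i-Pr2NEt faster than the ring closes and only the (R)-enantiomer can keep the ring B aryl group equatorial in the chair-like transition state that the catalyst permits. The step needs umpolung of the aryl and not of the aliphatic aldehyde, which the substrate supports in that the C3 aldehyde is alpha-branched and carries an electronegative alpha-substituent, a class that serves as acceptor rather than donor in carbene-catalysed cross-benzoin reactions, and any isomeric 4-hydroxychroman-3-one would drain through the enediol to the conjugated aryl ketone. Because the diequatorial trans ketol is lower in energy than the cis isomer, any slow enolisation at C3 after ring closure pushes the diastereomer distribution the same way.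

**Step 11**
Reactants: 14 (2R,3R)-3-hydroxy-7-methoxy-5-(methoxymethoxy)-2-[4-methoxy-3-(methoxymethoxy)phenyl]-8-(3-methylbut-2-en-1-yl)chroman-4-one
Product: 15 (2R,3R)-3,5-dihydroxy-2-(3-hydroxy-4-methoxyphenyl)-7-methoxy-8-(3-methylbut-2-en-1-yl)chroman-4-one
Conditions: HCl (1.25 M in MeOH), THF, 40 °C
Reagents that add atoms: none
Why: Acid-catalysed transacetalisation (MOM cleavage) in methanol: both aryl acetals exchange to dimethoxymethane, the prenyl group has no ortho phenol with which to cyclise, and C2 and C3 are not epimerised by dilute acid because ring B offers no free para hydroxyl to help open ring C.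

**Compound list**
1 | 2,4,6-trihydroxybenzaldehyde | O=Cc1c(O)cc(O)cc1O | starting material
2 | prenyl bromide | CC(C)=CCBr | starting material
3 | 2,4,6-trihydroxy-3-(3-methylbut-2-en-1-yl)benzaldehyde | O=Cc1c(O)cc(O)c(CC=C(C)C)c1O | intermediate
4 | 2,6-dihydroxy-4-methoxy-3-(3-methylbut-2-en-1-yl)benzaldehyde | O=Cc1c(O)cc(OC)c(CC=C(C)C)c1O | intermediate
5 | 2-hydroxy-4-methoxy-6-(methoxymethoxy)-3-(3-methylbut-2-en-1-yl)benzaldehyde | O=Cc1c(OCOC)cc(OC)c(CC=C(C)C)c1O | intermediate
6 | 2-(3-hydroxy-4-methoxyphenyl)acetic acid | COc1ccc(CC(=O)O)cc1O | starting material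
7 | methyl 2-(3-hydroxy-4-methoxyphenyl)acetate | COC(=O)Cc1ccc(OC)c(O)c1 | intermediate
8 | methyl 2-[4-methoxy-3-(methoxymethoxy)phenyl]acetate | COC(=O)Cc1ccc(OC)c(OCOC)c1 | intermediate
9 | lithium enolate of 8 (not isolated; double-bond geometry without consequence) | [Li+].COC([O-])=Cc1ccc(OC)c(OCOC)c1 | intermediate
10 | methyl (±)-2-bromo-2-[4-methoxy-3-(methoxymethoxy)phenyl]acetate (racemate) | COC(=O)C(Br)c1ccc(OC)c(OCOC)c1 | intermediate
11 | methyl (±)-2-[2-formyl-5-methoxy-3-(methoxymethoxy)-6-(3-methylbut-2-en-1-yl)phenoxy]-2-[4-methoxy-3-(methoxymethoxy)phenyl]acetate (racemate) | O=Cc1c(OCOC)cc(OC)c(CC=C(C)C)c1OC(C(=O)OC)c1ccc(OC)c(OCOC)c1 | intermediate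
12 | (±)-2-[2-(hydroxymethyl)-5-methoxy-3-(methoxymethoxy)-6-(3-methylbut-2-en-1-yl)phenoxy]-2-[4-methoxy-3-(methoxymethoxy)phenyl]ethan-1-ol (racemate) | OCc1c(OCOC)cc(OC)c(CC=C(C)C)c1OC(CO)c1ccc(OC)c(OCOC)c1 | intermediate
13 | 4-methoxy-6-(methoxymethoxy)-2-{1-[4-methoxy-3-(methoxymethoxy)phenyl]-2-oxoethoxy}-3-(3-methylbut-2-en-1-yl)benzaldehyde (used as the C2-epimerising racemate; the (R)-enantiomer that is consumed is drawn) | O=Cc1c(OCOC)cc(OC)c(CC=C(C)C)c1O[C@@H](C=O)c1ccc(OC)c(OCOC)c1 | intermediate
14 | (2R,3R)-3-hydroxy-7-methoxy-5-(methoxymethoxy)-2-[4-methoxy-3-(methoxymethoxy)phenyl]-8-(3-methylbut-2-en-1-yl)chroman-4-one | COc1ccc([C@H]2Oc3c(CC=C(C)C)c(OC)cc(OCOC)c3C(=O)[C@@H]2O)cc1OCOC | intermediate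
15 | (2R,3R)-3,5-dihydroxy-2-(3-hydroxy-4-methoxyphenyl)-7-methoxy-8-(3-methylbut-2-en-1-yl)chroman-4-one | COc1ccc([C@H]2Oc3c(CC=C(C)C)c(OC)cc(O)c3C(=O)[C@@H]2O)cc1O | target

Total step count: 11. Longest linear sequence: 8 steps (1, 2, 3, 7, 8, 9, 10, 11; the ring B branch 4, 5, 6, 7–11 is equally long).

**Steps most likely to fail**

Step 10. Several processes compete with the intended closure:
- The carbene may engage the more electrophilic side-chain aldehyde. Expulsion of the ring A aryloxide from C2 (internal redox) would then break the ether link.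
- The amine may trigger a five-membered aldol closure of the C2 enolate onto the ring A formyl group.
- Addition to the di-ortho-substituted, electron-rich formyl group may be too slow.
- The catalyst may discriminate poorly between the two C2 enantiomers.
- Traces of air may dehydrogenate the ketol.

The fallback sets out from 13 and makes the C3–C4 bond reductively instead of by umpolung. SmI2 (THF, t-BuOH, −78 °C) couples the two aldehydes in a ketyl pinacol cyclisation to the racemic 2,3-trans-3,4-cis flavan-3,4-diol F1. One equivalent of 2-iodoxybenzoic acid in DMSO oxidises 1,2-diols without cleaving them and should take the electron-rich benzylic C4 carbinol first. This gives the racemic trans ketol, that is 14 together with its (2S,3S)-enantiomer F2. Preparative chromatography on an amylose carbamate chiral stationary phase removes the latter, and the sequence comes back to the route at 14.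

Step 9. Three processes are of concern:
- Acid may ionise the trialkoxybenzylic alcohol.
- After the first oxidation the remaining alcohol may add to the new aldehyde as a seven-membered lactol and be oxidised further.
- The alpha-aryl aldehyde may enolise and autoxidise during handling.

The fallback sets out from 11 and never touches the aryl aldehyde. LiOH (THF/H2O, 0 °C) gives the racemic carboxylic acid F3. EtSH, EDC·HCl and catalytic DMAP in CH2Cl2 give the racemic S-ethyl thioester F4. Fukuyama reduction (Et3SiH, Pd/C, acetone, rt), which tolerates aldehydes and trisubstituted alkenes, delivers the side-chain aldehyde directly and comes back to the route at 13, replacing steps 8 and 9.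

Step 1. Double or geminal C-alkylation with loss of aromaticity and competing O-alkylation may consume the phloroglucinol. The later discrimination between O2 and O6 in step 3 rests on this intermediate as well.

The fallback sets out from 1 and places the prenyl group by rearrangement, so that symmetry settles every regiochemical question.
- Me2SO4/K2CO3 in acetone gives the symmetrical 2,6-dihydroxy-4-methoxybenzaldehyde F5.
- One equivalent of bromide 10 with K2CO3 in DMF gives the racemic monoether F6, either hydroxyl leading to the same compound.
- Prenyl bromide 2 with K2CO3 in acetone caps the remaining hydroxyl as the racemic aryl prenyl ether F7.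
- Heating in N,N-diethylaniline at about 200 °C starts a para-Claisen–Cope sequence. This carries the prenyl group over the open ortho carbon to the position para to that oxygen, between O1 and the methoxy group, giving the racemic phenol F8.
- MOMCl/i-Pr2NEt then comes back to the route at 11, replacing steps 1–3 and 7.

**Further compounds**
F1 | step 10 | (2R*,3S*,4S*)-7-methoxy-5-(methoxymethoxy)-2-[4-methoxy-3-(methoxymethoxy)phenyl]-8-(3-methylbut-2-en-1-yl)chromane-3,4-diol (racemate, drawn as the (2R,3S,4S)-enantiomer) | COc1ccc([C@H]2Oc3c(CC=C(C)C)c(OC)cc(OCOC)c3[C@H](O)[C@@H]2O)cc1OCOC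
F2 | step 10 | (2S,3S)-3-hydroxy-7-methoxy-5-(methoxymethoxy)-2-[4-methoxy-3-(methoxymethoxy)phenyl]-8-(3-methylbut-2-en-1-yl)chroman-4-one (enantiomer of 14) | COc1ccc([C@@H]2Oc3c(CC=C(C)C)c(OC)cc(OCOC)c3C(=O)[C@H]2O)cc1OCOC
F3 | step 9 | (±)-2-[2-formyl-5-methoxy-3-(methoxymethoxy)-6-(3-methylbut-2-en-1-yl)phenoxy]-2-[4-methoxy-3-(methoxymethoxy)phenyl]acetic acid | O=Cc1c(OCOC)cc(OC)c(CC=C(C)C)c1OC(C(=O)O)c1ccc(OC)c(OCOC)c1
F4 | step 9 | S-ethyl (±)-2-[2-formyl-5-methoxy-3-(methoxymethoxy)-6-(3-methylbut-2-en-1-yl)phenoxy]-2-[4-methoxy-3-(methoxymethoxy)phenyl]ethanethioate | O=Cc1c(OCOC)cc(OC)c(CC=C(C)C)c1OC(C(=O)SCC)c1ccc(OC)c(OCOC)c1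
F5 | step 1 | 2,6-dihydroxy-4-methoxybenzaldehyde | O=Cc1c(O)cc(OC)cc1O
F6 | step 1 | methyl (±)-2-(2-formyl-3-hydroxy-5-methoxyphenoxy)-2-[4-methoxy-3-(methoxymethoxy)phenyl]acetate | O=Cc1c(O)cc(OC)cc1OC(C(=O)OC)c1ccc(OC)c(OCOC)c1
F7 | step 1 | methyl (±)-2-{2-formyl-5-methoxy-3-[(3-methylbut-2-en-1-yl)oxy]phenoxy}-2-[4-methoxy-3-(methoxymethoxy)phenyl]acetate | O=Cc1c(OCC=C(C)C)cc(OC)cc1OC(C(=O)OC)c1ccc(OC)c(OCOC)c1
F8 | step 1 | methyl (±)-2-[2-formyl-3-hydroxy-5-methoxy-6-(3-methylbut-2-en-1-yl)phenoxy]-2-[4-methoxy-3-(methoxymethoxy)phenyl]acetate | O=Cc1c(O)cc(OC)c(CC=C(C)C)c1OC(C(=O)OC)c1ccc(OC)c(OCOC)c1
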